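The earlier runs and the new flask are calculated with made-up constants; scatter was added.

How much product stands at the end of red, blue and violet, and which way does it move as the substrate charged grows?

in all of them: free catalyst 8.2 mol%

| flask | substrate | partner | capture agent | remark | time |
|---|---|---|---|---|---|
| east | 16 mM | 0.50 equiv | 2.9 mM | run made earlier |  |
| north-west | 25 mM | 0.50 equiv | 2.9 mM | run made earlier |  |
| red | 20 mM | 0.500 equiv | 2.90 mM |  | 40 h |
| blue | 30 mM | 0.500 equiv | 2.90 mM |  | 40 h |
| violet | 40 mM | 0.500 equiv | 2.90 mM |  | 40 h |

| run | time / h | product / % |
|---|---|---|
| east | 2.50 | 9.2 |
| east | 8.00 | 17.0 |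
| east | 12.0 | 19.5 |
| east | 20.0 | 19.0 |
| north-west | 2.50 | 10.5 |
| north-west | 8.00 | 22.4 |
| north-west | 12.0 | 19.8 |
| north-west | 20.0 | 22.1 |

(readings scatter by 1 percentage point)

- [product] at the end for red, blue, violet, in this order
- how that number moves from the first to the last of them (hardly changes / falls, then rises / falls all the way / rises all the way / rises, then falls)

- "hardly changes" means that all values lie within two and a half points (for a concentration: within two and a half percent of the largest)

1. I take each plateau as the mean of the last two readings: 19.2% in east and 21.0% in north-west. The first rung of the ladder of time scales is the rise. At 2.50 h, east has reached about half of its plateau, and north-west about half of its own.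

2. The next rung is the flat stretch. From 12.0 h to 20.0 h, east moves by −0.5 percentage points and north-west by 2.3 points. Each reading scatters by 1 point, so I read no drift.

3. The last rung is the asked time, 40 h, twice the last reading's time. I therefore treat the question as one about plateaus, although this is an extrapolation.

4. In concentration the plateaus are 3.08 mM in east and 5.24 mM in north-west. The logarithm of their ratio over the logarithm of the ratio of the charges gives 1.19. This reading is the plateau order: the percent change of plateau [product] per percent of substrate charged, with partner equivalents, catalyst loading and [capture agent] held fixed.

5. Scaling north-west by this order, I reckon 4.02 mM for red, 6.51 mM for blue and 9.16 mM for violet. Blue and violet lie beyond the charges tried.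

6. The forecast gives 4.2 mM, 6.6 mM and 9.2 mM, so that [product] rises all the way, on the ground that “the catalyst seems to die, or the reaction stalls”. My figures for red and blue are lower, but they run the same way.

7. The flasks give 4.09 mM, 6.73 mM and 9.50 mM, so the product rises all the way.

    partner + free catalyst → catalyst intermediate A (k = 330 L mol⁻¹ min⁻¹)
    substrate + catalyst intermediate A → catalyst intermediate B (k = 0.700 L mol⁻¹ min⁻¹)
    catalyst intermediate B → by-product + catalyst intermediate C (k = 0.0630 min⁻¹)
    catalyst intermediate C → free catalyst + product (k = 0.0610 min⁻¹)
    catalyst intermediate B + capture agent → trapped intermediate (k = 0.240 L mol⁻¹ min⁻¹)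
    partner → decomposed reagent (k = 0.00970 min⁻¹)

In violet, partner, the limiting reagent, stands at 0% of its charge at 40.0 h, beside 10.4 mM of decomposed reagent. Starting from red's 4.09 mM, the plateau order of 1.19 gives 6.63 mM for blue, where the flask holds 6.73 mM, and 9.33 mM for violet, where it holds 9.50 mM. The local order at violet is 1.2.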